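**Retrosynthetic overview**

1. Biosynthetic model: Dieckmann closure of the tetramate; reductive cyclisation zipping the two polyene tails into the 5/5 unit (C5–C28, then C3–C29); closure of the 5/8 unit; late oxidation at C2.
2. Last disconnections: C20=C21 (Knoevenagel, closes the 11-membered lactam) and the N13–C12 amide, giving tetracyclic acid 27 and the ornithine-derived tetramate 32 (Lacey–Dieckmann).
3. Ring D: C23=C24 by ring-closing metathesis, after an Ireland–Claisen rearrangement has made C11–C22 and both stereocentres. This part departs from the biosynthetic model: a tethered [4+4] would put ring D anti to ring B, whereas the target has all four ring-C hydrogens cis.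
4. Rings B and A: one reductive radical bicyclisation on an all-cis cyclopentane. That cyclopentane (ring C) is the ring of cyclopentadiene; its four stereocentres come from an endo Diels–Alder reaction followed by norbornene opening.
5. Ring order: C (bought) → B + A (one step) → D → tetramate (side branch) → 11-membered macrolactam.

Labels: C1–C31 follow the atom order of the target SMILES (positions 13 and 18 are nitrogen).

Assumption: centres that are erased later (C5 carbinol/xanthate, C2 silyloxy carbon) are carried as epimer pairs and left undefined in the SMILES; propenyl groups from metathesis are E/Z mixtures drawn E; the antipodal Diels–Alder catalyst is used if the sense of induction turns out opposite.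

**Route**

Step 1
Reactants: 1 cyclopenta-1,3-diene (cracked from dicyclopentadiene); 2 cyclopent-2-en-1-one
Product: 3 endo-tricyclo[5.2.1.0^2,6]dec-8-en-3-one
Conditions: (R)-3,3-diphenyl-1-(2-methylphenyl)tetrahydro-1H,3H-pyrrolo[1,2-c][1,3,2]oxazaborole·(CF3SO2)2NH (20 mol %), CH2Cl2, −78 → −40 °C
Reagents that add atoms: none
Why: Lewis-acid-catalysed Diels–Alder reaction; the endo rule puts the enone carbons (C7, C8) cis to the etheno bridge (C24, C28), so all four future ring-C substituents are cis, and the chiral oxazaborolidinium cation fixes the absolute sense.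

Step 2
Reactants: 3 endo adduct; 4 (Z)-but-2-ene
Product: 5 all-cis 6,8-dipropenyl-cis-bicyclo[3.3.0]octan-2-one
Conditions: second-generation Grubbs catalyst RuCl2(=CHPh)(H2IMes)(PCy3) (2 mol %), excess 4, CH2Cl2, 0 °C → rt, sealed tube
Reagents that add atoms: none
Why: ring-opening cross-metathesis driven by norbornene strain; no stereocentre is touched and both propenyl groups stay cis to the fused cyclopentanone.

Step 3
Reactants: 5 bicyclic ketone
Product: 7 α-hydroxy ketone (3-hydroxy derivative of 5), via lithium enolate 6 (not isolated)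
Conditions: LiN(i-Pr)2, THF, −78 °C; then 3-phenyl-2-(phenylsulfonyl)oxaziridine, −78 °C; aq. NH4Cl
Reagents that add atoms: 3-phenyl-2-(phenylsulfonyl)oxaziridine, O=S(=O)(N1OC1c1ccccc1)c1ccccc1
Why: kinetic deprotonation on the CH2 side (C5) and Davis α-hydroxylation; the new carbinol centre is lost in step 4.

Step 4
Reactants: 7 α-hydroxy ketone
Product: 8 methyl all-cis-2-(2-oxoethyl)-3,5-dipropenylcyclopentane-1-carboxylate
Conditions: Pb(OAc)4, MeOH/PhH (1:1), 0 °C
Reagents that add atoms: methanol, CO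
Why: Criegee-type oxidative cleavage of the α-ketol in methanol gives the methyl ester (C9) and the aldehyde (C5) without base, so C8 keeps its configuration.

Step 5
Reactants: 8 ester aldehyde; 9 2-(2-bromoethyl)-2-methyl-1,3-dioxolane
Product: 12 S-methyl xanthate of the C5 carbinol, via alkyllithium 10 (not isolated), via lithium alkoxide 11 (not isolated)
Conditions: 9, t-BuLi (2 equiv), Et2O, −78 °C; 8, THF, −78 °C; CS2, then MeI, −78 → 0 °C
Reagents that add atoms: carbon disulfide, S=C=S; iodomethane, CI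
Why: bromine–lithium exchange and 1,2-addition to the aldehyde (much faster than to the hindered ester at −78 °C), then xanthate formation from the alkoxide before it can lactonise; the C5 centre does not matter because it becomes a radical.

Step 6
Reactants: 12 xanthate ketal
Product: 13 methyl ketone xanthate
Conditions: PPTS (cat.), acetone/H2O (10:1), 50 °C
Reagents that add atoms: water, O
Why: acid-catalysed hydrolysis of the dioxolane; xanthate, ester and alkenes are inert.

Step 7
Reactants: 13 methyl ketone xanthate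
Product: 14 (Z)-tert-butyldimethylsilyl enol ether (C3=C2)
Conditions: t-BuMe2SiCl, NaI, Et3N, MeCN, 40 °C
Reagents that add atoms: tert-butyl(chloro)dimethylsilane, CC(C)(C)[Si](C)(C)Cl
Why: soft enolisation under equilibrating conditions gives the more substituted (Z)-enol ether, the radical acceptor for ring A.

Step 8
Reactants: 14 silyl enol ether xanthate
Product: 15 tricyclic ester (rings A, B, C)
Conditions: Bu3SnH (1.3 equiv, syringe pump), AIBN (cat.), PhH (5 mM), 80 °C
Reagents that add atoms: none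
Why: Barton–McCombie radical generation and tandem 5-exo-trig/5-exo-trig cyclisation through Beckwith–Houk chair transition states: the C5 radical adds to C28 of the cis propenyl group with both new substituents exo on the cis-fused bicycle (sets C5, C28), then the C29 radical adds to C3 with methyl anti to C27 and the silyloxyethyl group exo (sets C29, C3); C2 forms as an epimer pair that is erased in step 21.

Step 9
Reactants: 15 tricyclic ester
Product: 16 tricyclic aldehyde (C9)
Conditions: i-Bu2AlH (1.1 equiv), CH2Cl2, −78 °C; aq. KNaC4H4O6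
Reagents that add atoms: none
Why: partial ester reduction through the stable aluminium hemiacetal at −78 °C; the aldehyde is used at once to avoid epimerisation at C8.

Step 10
Reactants: 16 tricyclic aldehyde; 17 (2-carboxyethyl)triphenylphosphonium bromide
Product: 19 (Z)-β,γ-unsaturated acid, via phosphorus ylide 18 (not isolated)
Conditions: 17, NaN(SiMe3)2 (2.1 equiv), THF, −78 → 0 °C; 16, −78 °C → rt; cold 1 M HCl
Reagents that add atoms: none
Why: Wittig reaction of a non-stabilised carboxylate ylide under lithium-free conditions gives the (Z)-C9=C10 alkene; no new stereocentre.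

Step 11
Reactants: 20 (tert-butyldimethylsilyloxy)acetaldehyde; 21 1-(triphenyl-λ5-phosphanylidene)propan-2-one
Product: 22 (E)-5-(tert-butyldimethylsilyloxy)pent-3-en-2-one
Conditions: CH2Cl2, rt
Reagents that add atoms: none
Why: Wittig reaction of a stabilised ylide gives the (E)-enone.

Step 12
Reactants: 22 enone
Product: 23 (R,E)-5-(tert-butyldimethylsilyloxy)pent-3-en-2-ol
Conditions: (S)-1-methyl-3,3-diphenyltetrahydro-1H,3H-pyrrolo[1,2-c][1,3,2]oxazaborole (10 mol %), catecholborane, PhMe, −78 °C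
Reagents that add atoms: none
Why: Corey–Bakshi–Shibata reduction, with the alkenyl group as the large substituent, gives the (R)-carbinol.

Step 13
Reactants: 19 (Z)-acid; 23 (R)-allylic alcohol
Product: 24 allylic ester
Conditions: EDC·HCl, DMAP (10 mol %), CH2Cl2, 0 °C
Reagents that add atoms: none
Why: Steglich esterification at 0 °C, mild enough to keep the β,γ-unsaturated acid from conjugating.

Step 14
Reactants: 24 allylic ester
Product: 26 anti-2-alkenyl-3-(silyloxymethyl)hex-4-enoic acid, via silyl ketene acetal 25 (not isolated)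
Conditions: LiN(i-Pr)2, Me3SiCl/Et3N, THF, −78 °C → rt; then 1 M HCl
Reagents that add atoms: none
Why: Ireland–Claisen rearrangement; the kinetic (E)-enolate and the (E)-allyl unit pass through a chair with the carbinol methyl equatorial, which gives the anti C11/C22 pair with 1,3-chirality transfer from the (R)-carbinol and a new (E)-propenyl group on C22.

Step 15
Reactants: 26 Claisen acid
Product: 27 tetracyclic acid (rings A, B, C, D)
Conditions: second-generation Grubbs catalyst RuCl2(=CHPh)(H2IMes)(PCy3) (5 mol %), CH2Cl2 (2 mM), 40 °C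
Reagents that add atoms: none
Why: ring-closing metathesis of the two propenyl groups; the cis arms on ring C and the (Z)-C9=C10 alkene preorganise the eight-membered ring, in which the new C23=C24 alkene can only be cis.

Step 16
Reactants: 28 methyl Nδ-Boc-L-ornithinate hydrochloride; 29 3-(allyloxy)-3-oxopropanoic acid
Product: 30 Nα-(allyl malonyl) ornithine ester
Conditions: EDC·HCl, HOBt, i-Pr2NEt, CH2Cl2, 0 °C → rt
Reagents that add atoms: none
Why: carbodiimide amide coupling on the α-amine of L-ornithine, the source of C17.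

Step 17
Reactants: 30 malonamide
Product: 31 Boc-protected 3-(allyloxycarbonyl)tetramic acid
Conditions: KOt-Bu (2.1 equiv), THF, 0 °C, 20 min; then 1 M HCl
Reagents that add atoms: none
Why: Lacey–Dieckmann cyclisation of the malonamide onto the methyl ester closes the tetramate as in the biosynthesis; short exposure to base limits epimerisation at C17.

Step 18
Reactants: 31 Boc tetramate
Product: 32 ammonium trifluoroacetate of the aminopropyl tetramate
Conditions: CF3CO2H/CH2Cl2 (1:3), 0 °C
Reagents that add atoms: trifluoroacetic acid, OC(=O)C(F)(F)F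
Why: acidolysis of the Boc carbamate; the allyl ester and the tetramate survive.

Step 19
Reactants: 27 tetracyclic acid; 32 ammonium salt
Product: 33 amide
Conditions: EDC·HCl, HOAt, i-Pr2NEt, DMF, 0 °C
Reagents that add atoms: none
Why: carbodiimide/HOAt amide coupling at low temperature and low base load, to avoid epimerisation or conjugation at C11.

Step 20
Reactants: 33 bis-silyl ether
Product: 34 diol
Conditions: HF·pyridine, pyridine/THF, 0 °C → rt
Reagents that add atoms: none
Why: fluoride-mediated cleavage of both silyl ethers under buffered conditions.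

Step 21
Reactants: 34 diol
Product: 35 keto aldehyde
Conditions: Dess–Martin periodinane, NaHCO3, CH2Cl2, 0 °C
Reagents that add atoms: none
Why: Dess–Martin oxidation of both alcohols (C2 to the methyl ketone, C21 to the aldehyde) at neutral pH keeps C3 and C22 intact and removes the C2 epimer pair.

Step 22
Reactants: 35 keto aldehyde
Product: 37 combamide C, via tetramic acid 36 (not isolated)
Conditions: Pd(OAc)2 (5 mol %), PPh3 (20 mol %), HCO2H, Et3N, THF (1 mM), rt → 40 °C
Reagents that add atoms: none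
Why: Proposed new method: Tsuji deallylation–decarboxylation (π-allylpalladium carboxylate, loss of CO2, formate as hydride donor) unmasks the 3-unsubstituted tetramic acid 36, whose C20 then condenses with the C21 aldehyde (Knoevenagel) in the Et3N/HCO2H buffer at high dilution; the closest known reactions are palladium-catalysed decarboxylative deallylation of allyl β-keto esters and Knoevenagel condensation of tetramic acids with aldehydes, and the 11-membered ring allows only the cis-cycloalkene geometry of C20=C21 found in the target.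

**Compound list**

1 | cyclopenta-1,3-diene | C1=CC=CC1 | starting material
2 | cyclopent-2-en-1-one | O=C1C=CCC1 | starting material
3 | endo-tricyclo[5.2.1.0^2,6]dec-8-en-3-one (cyclopentanone endo) | O=C1CC[C@@H]2[C@H]1[C@@H]3C=C[C@H]2C3 | intermediate
4 | (Z)-but-2-ene | C/C=C\C | starting material
5 | all-cis 6,8-di[(E)-prop-1-enyl]-cis-bicyclo[3.3.0]octan-2-one | O=C1CC[C@@H]2[C@H]1[C@H](/C=C/C)C[C@@H]2/C=C/C | intermediate
6 | lithium enolate of 5 (C9–C5 enolate) | [Li+].[O-]C1=CC[C@@H]2[C@H]1[C@H](/C=C/C)C[C@@H]2/C=C/C | intermediate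
7 | 3-hydroxy derivative of 5 (α-ketol, carbinol epimers) | O=C1C(O)C[C@@H]2[C@H]1[C@H](/C=C/C)C[C@@H]2/C=C/C | intermediate
8 | methyl all-cis-2-(2-oxoethyl)-3,5-di[(E)-prop-1-enyl]cyclopentane-1-carboxylate (ring C: C8 ester, C7 CH2CHO, C27 and C25 propenyl) | O=CC[C@@H]1[C@H](C(=O)OC)[C@H](/C=C/C)C[C@@H]1/C=C/C | intermediate
9 | 2-(2-bromoethyl)-2-methyl-1,3-dioxolane | CC1(CCBr)OCCO1 | starting material
10 | [2-(2-methyl-1,3-dioxolan-2-yl)ethyl]lithium | [Li]CCC1(C)OCCO1 | intermediate
11 | lithium alkoxide from addition of 10 to the aldehyde of 8 (C5 epimers) | [Li+].[O-]C(CCC1(C)OCCO1)C[C@@H]1[C@H](C(=O)OC)[C@H](/C=C/C)C[C@@H]1/C=C/C | intermediate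
12 | O-alkyl S-methyl xanthate of the C5 carbinol, ketone as dioxolane | CC1(CCC(OC(=S)SC)C[C@@H]2[C@H](C(=O)OC)[C@H](/C=C/C)C[C@@H]2/C=C/C)OCCO1 | intermediate
13 | xanthate with free methyl ketone (C2) | CC(=O)CCC(OC(=S)SC)C[C@@H]1[C@H](C(=O)OC)[C@H](/C=C/C)C[C@@H]1/C=C/C | intermediate
14 | xanthate with (Z)-C3=C2 tert-butyldimethylsilyl enol ether | C/C(O[Si](C)(C)C(C)(C)C)=C/CC(OC(=S)SC)C[C@@H]1[C@H](C(=O)OC)[C@H](/C=C/C)C[C@@H]1/C=C/C | intermediate
15 | tricyclic ester, rings A–B–C cis-anti-cis: C8 CO2Me, C25 (E)-propenyl, C29 methyl, C3 1-(silyloxy)ethyl (C2 epimers) | CC(O[Si](C)(C)C(C)(C)C)[C@@H]1C[C@H]2C[C@@H]3[C@H](C(=O)OC)[C@H](/C=C/C)C[C@@H]3[C@H]2[C@@H]1C | intermediate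
16 | tricyclic C9 aldehyde | CC(O[Si](C)(C)C(C)(C)C)[C@@H]1C[C@H]2C[C@@H]3[C@H](C=O)[C@H](/C=C/C)C[C@@H]3[C@H]2[C@@H]1C | intermediate
17 | (2-carboxyethyl)triphenylphosphonium bromide | OC(=O)CC[P+](c1ccccc1)(c1ccccc1)c1ccccc1.[Br-] | starting material
18 | sodium 3-(triphenyl-λ5-phosphanylidene)propanoate | [Na+].[O-]C(=O)CC=P(c1ccccc1)(c1ccccc1)c1ccccc1 | intermediate
19 | tricyclic (Z)-but-3-enoic acid (C9=C10 Z, C12 acid) | CC(O[Si](C)(C)C(C)(C)C)[C@@H]1C[C@H]2C[C@@H]3[C@H](/C=C\CC(=O)O)[C@H](/C=C/C)C[C@@H]3[C@H]2[C@@H]1C | intermediate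
20 | (tert-butyldimethylsilyloxy)acetaldehyde | O=CCO[Si](C)(C)C(C)(C)C | starting material
21 | 1-(triphenyl-λ5-phosphanylidene)propan-2-one | CC(=O)C=P(c1ccccc1)(c1ccccc1)c1ccccc1 | starting material
22 | (E)-5-(tert-butyldimethylsilyloxy)pent-3-en-2-one | CC(=O)/C=C/CO[Si](C)(C)C(C)(C)C | intermediate
23 | (R,E)-5-(tert-butyldimethylsilyloxy)pent-3-en-2-ol | C[C@@H](O)/C=C/CO[Si](C)(C)C(C)(C)C | intermediate
24 | ester of 19 with 23 | CC(O[Si](C)(C)C(C)(C)C)[C@@H]1C[C@H]2C[C@@H]3[C@H](/C=C\CC(=O)O[C@H](C)/C=C/CO[Si](C)(C)C(C)(C)C)[C@H](/C=C/C)C[C@@H]3[C@H]2[C@@H]1C | intermediate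
25 | trimethylsilyl ketene acetal of 24 (C10 cis to the allyloxy oxygen) | CC(O[Si](C)(C)C(C)(C)C)[C@@H]1C[C@H]2C[C@@H]3[C@H](/C=C\C=C(\O[Si](C)(C)C)O[C@H](C)/C=C/CO[Si](C)(C)C(C)(C)C)[C@H](/C=C/C)C[C@@H]3[C@H]2[C@@H]1C | intermediate
26 | Claisen acid: C11 CO2H, C22 CH2OSi and (E)-propenyl, C11/C22 anti, ring D open | CC(O[Si](C)(C)C(C)(C)C)[C@@H]1C[C@H]2C[C@@H]3[C@H](/C=C\[C@@H]([C@@H](CO[Si](C)(C)C(C)(C)C)/C=C/C)C(=O)O)[C@H](/C=C/C)C[C@@H]3[C@H]2[C@@H]1C | intermediate
27 | tetracyclic acid, rings A–D (cycloocta-1,5-diene closed) | CC(O[Si](C)(C)C(C)(C)C)[C@@H]1C[C@H]2C[C@@H]3[C@@H]4/C=C\[C@@H]([C@@H](CO[Si](C)(C)C(C)(C)C)/C=C\[C@@H]4C[C@@H]3[C@H]2[C@@H]1C)C(=O)O | intermediate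
28 | methyl Nδ-(tert-butoxycarbonyl)-L-ornithinate hydrochloride | CC(C)(C)OC(=O)NCCC[C@H]([NH3+])C(=O)OC.[Cl-] | starting material
29 | 3-(allyloxy)-3-oxopropanoic acid (monoallyl malonate) | OC(=O)CC(=O)OCC=C | starting material
30 | methyl Nα-(allyl malonyl)-Nδ-Boc-L-ornithinate | CC(C)(C)OC(=O)NCCC[C@H](NC(=O)CC(=O)OCC=C)C(=O)OC | intermediate
31 | allyl (5S)-5-[3-(Boc-amino)propyl]-4-hydroxy-2-oxo-2,5-dihydro-1H-pyrrole-3-carboxylate | CC(C)(C)OC(=O)NCCC[C@@H]1NC(=O)C(C(=O)OCC=C)=C1O | intermediate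
32 | trifluoroacetate salt of the free amine of 31 | [NH3+]CCC[C@@H]1NC(=O)C(C(=O)OCC=C)=C1O.[O-]C(=O)C(F)(F)F | intermediate
33 | amide of 27 with 32 (both silyl ethers, allyl ester) | CC(O[Si](C)(C)C(C)(C)C)[C@@H]1C[C@H]2C[C@@H]3[C@@H]4/C=C\[C@@H]([C@@H](CO[Si](C)(C)C(C)(C)C)/C=C\[C@@H]4C[C@@H]3[C@H]2[C@@H]1C)C(=O)NCCC[C@@H]5NC(=O)C(C(=O)OCC=C)=C5O | intermediate
34 | diol (C2 carbinol epimers, C21 CH2OH) | CC(O)[C@@H]1C[C@H]2C[C@@H]3[C@@H]4/C=C\[C@@H]([C@@H](CO)/C=C\[C@@H]4C[C@@H]3[C@H]2[C@@H]1C)C(=O)NCCC[C@@H]5NC(=O)C(C(=O)OCC=C)=C5O | intermediate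
35 | keto aldehyde (C2 ketone, C21 aldehyde, allyl ester) | CC(=O)[C@@H]1C[C@H]2C[C@@H]3[C@@H]4/C=C\[C@@H]([C@@H](C=O)/C=C\[C@@H]4C[C@@H]3[C@H]2[C@@H]1C)C(=O)NCCC[C@@H]5NC(=O)C(C(=O)OCC=C)=C5O | intermediate
36 | 3-unsubstituted tetramic acid (pyrrolidine-2,4-dione) with C21 aldehyde | CC(=O)[C@@H]1C[C@H]2C[C@@H]3[C@@H]4/C=C\[C@@H]([C@@H](C=O)/C=C\[C@@H]4C[C@@H]3[C@H]2[C@@H]1C)C(=O)NCCC[C@@H]5NC(=O)CC5=O | intermediate
37 | combamide C | CC(=O)[C@@H]1C[C@H]2C[C@@H]3[C@@H]4/C=C\[C@@H]5C(=O)NCCC[C@@H]6NC(=O)/C(=C/[C@H]5/C=C\[C@@H]4C[C@@H]3[C@H]2[C@@H]1C)C6=O | target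

**Where the stereocentres come from**

- C7, C8, C25, C27: step 1 (endo Diels–Alder, catalyst control).
- C5, C28, C29, C3: step 8 (radical bicyclisation).
- C11, C22: step 14 (Ireland–Claisen, chirality transfer from 23).
- C17: L-ornithine (28).
- Alkene geometries: C9=C10 in step 10; C23=C24 in step 15 (ring-enforced); C20=C21 in step 22 (ring-enforced).

**Step count**

Total steps: 22. Longest linear sequence: 17 (steps 1–10, 13–15, 19–22).

**Three steps most likely to fail**

Step 8 (radical bicyclisation). The risk is that the stannane reduces the C29 radical before the slower closure onto the electron-rich enol ether, or that the second ring forms with poor selectivity. The fallback sets out from 14 and comes back at 15. Compound 14 is heated with dilauroyl peroxide (1.3 equiv, added in portions) in 1,2-dichloroethane at reflux with no hydride donor. Undecyl radicals attack the thiocarbonyl sulfur, the C5 radical runs through the same two 5-exo closures, and the α-silyloxy radical at C2 is oxidised by the peroxide to the cation, which loses the silyl group to give the tricyclic methyl ketone ester F1. NaBH4/CeCl3 in MeOH at −40 °C reduces only the ketone to the alcohol F2 (C2 epimers), and t-BuMe2SiOTf/2,6-lutidine in CH2Cl2 returns 15.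

Step 10 (Wittig reaction with the carboxyethyl ylide). The risk is that the β-carboxylate ylide eliminates to acrylate, or that the hindered aldehyde epimerises at C8 before it reacts. The fallback sets out from 16 and comes back at 19. Aldehyde 16 is treated with the dianion made from (3-hydroxypropyl)triphenylphosphonium bromide and NaN(SiMe3)2 (2 equiv) in THF at −78 °C, which has no β-carboxylate and gives the (Z)-homoallylic alcohol F3. Dess–Martin periodinane (NaHCO3, CH2Cl2, 0 °C) gives the β,γ-unsaturated aldehyde F4, and NaClO2/NaH2PO4/2-methylbut-2-ene in t-BuOH/H2O gives acid 19.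

Step 22 (closure of the 11-membered ring on the rigid tetracycle). The risk is ring strain in the trans-bridged lactam, oligomerisation, or loss of C22 by enolisation of the aldehyde. The fallback sets out from 26 and comes back at 37; it closes the 11-membered ring while ring D is still open and flexible, and forms ring D last. Claisen acid 26 is coupled with 32 (EDC·HCl, HOAt, i-Pr2NEt, DMF, 0 °C) to give the open-chain amide F5. HF·pyridine gives the diol F6, and Dess–Martin periodinane gives the keto aldehyde F7. Pd(OAc)2/PPh3/HCO2H/Et3N in dilute THF liberates the tetramic acid F8 (not isolated), which condenses with the C21 aldehyde to give the 11-membered alkylidene macrolactam F9. Ring-closing metathesis of the two propenyl groups of F9 with second-generation Grubbs catalyst RuCl2(=CHPh)(H2IMes)(PCy3) in CH2Cl2 at 40 °C then closes ring D and gives 37.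

Further compounds
F1 | step 8 | tricyclic ester with C2 methyl ketone | CC(=O)[C@@H]1C[C@H]2C[C@@H]3[C@H](C(=O)OC)[C@H](/C=C/C)C[C@@H]3[C@H]2[C@@H]1C
F2 | step 8 | tricyclic ester with C2 secondary alcohol (epimers) | CC(O)[C@@H]1C[C@H]2C[C@@H]3[C@H](C(=O)OC)[C@H](/C=C/C)C[C@@H]3[C@H]2[C@@H]1C
F3 | step 10 | tricyclic (Z)-homoallylic alcohol | CC(O[Si](C)(C)C(C)(C)C)[C@@H]1C[C@H]2C[C@@H]3[C@H](/C=C\CCO)[C@H](/C=C/C)C[C@@H]3[C@H]2[C@@H]1C
F4 | step 10 | tricyclic (Z)-β,γ-unsaturated aldehyde | CC(O[Si](C)(C)C(C)(C)C)[C@@H]1C[C@H]2C[C@@H]3[C@H](/C=C\CC=O)[C@H](/C=C/C)C[C@@H]3[C@H]2[C@@H]1C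
F5 | step 22 | amide of 26 with 32, ring D open | CC(O[Si](C)(C)C(C)(C)C)[C@@H]1C[C@H]2C[C@@H]3[C@H](/C=C\[C@@H]([C@@H](CO[Si](C)(C)C(C)(C)C)/C=C/C)C(=O)NCCC[C@@H]4NC(=O)C(C(=O)OCC=C)=C4O)[C@H](/C=C/C)C[C@@H]3[C@H]2[C@@H]1C
F6 | step 22 | diol of F5 | CC(O)[C@@H]1C[C@H]2C[C@@H]3[C@H](/C=C\[C@@H]([C@@H](CO)/C=C/C)C(=O)NCCC[C@@H]4NC(=O)C(C(=O)OCC=C)=C4O)[C@H](/C=C/C)C[C@@H]3[C@H]2[C@@H]1C
F7 | step 22 | keto aldehyde, ring D open | CC(=O)[C@@H]1C[C@H]2C[C@@H]3[C@H](/C=C\[C@@H]([C@@H](C=O)/C=C/C)C(=O)NCCC[C@@H]4NC(=O)C(C(=O)OCC=C)=C4O)[C@H](/C=C/C)C[C@@H]3[C@H]2[C@@H]1C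
F8 | step 22 | 3-unsubstituted tetramic acid, ring D open | CC(=O)[C@@H]1C[C@H]2C[C@@H]3[C@H](/C=C\[C@@H]([C@@H](C=O)/C=C/C)C(=O)NCCC[C@@H]4NC(=O)CC4=O)[C@H](/C=C/C)C[C@@H]3[C@H]2[C@@H]1C
F9 | step 22 | 11-membered alkylidene macrolactam, ring D open | CC(=O)[C@@H]1C[C@H]2C[C@@H]3[C@H](/C=C\[C@@H]4C(=O)NCCC[C@@H]5NC(=O)/C(=C/[C@H]4/C=C/C)C5=O)[C@H](/C=C/C)C[C@@H]3[C@H]2[C@@H]1C
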